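Ring B is a phloroglucinol whose oxygens on C2', C4' and C6' alternate with the chromone-bearing C1', the prenylated C3' and the unsubstituted C5'. This triketide pattern is stored in a 4-methoxy-3-prenyl-2-pyranone whose C6 methylene carries the chromone. In the key step Mg(OMe)2 in methanol opens that pyranone and the freed ketone enolate recloses on the new ester carbon, so the C1'–C2' bond and the whole of ring B, with its methyl ether and two phenols already differentiated, arise in one operation. The precursor is assembled from a chromone-3-acetic Weinreb amide and the dianion of prenylated methyl acetoacetate and is used as the free 7-phenol, so that the target is the direct product.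

Key step: step 10

Remark on the chemistry: primed locants are those of ring B (C1' is bonded to chromone C3); it is assumed that the 7-phenolate, a vinylogous carboxylate of the C4 carbonyl, makes chromone C2 inert to methoxide, which is why the 7-hydroxyl is unmasked before ring B is made and no acid is used once the ortho-prenyl phenol exists.

Step 1
Reactants: 1 resorcinol; 2 succinic anhydride
Product: 3 4-(2,4-dihydroxyphenyl)-4-oxobutanoic acid
Conditions: AlCl3 (3 equiv), PhNO2, 20 → 60 °C; then ice, aq HCl
Reagents that add atoms: none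
Why: Friedel–Crafts acylation: the AlCl3-activated anhydride attacks resorcinol at C4, para to one hydroxyl and ortho to the other, and the aluminium chelate of the resulting ortho-hydroxy ketone deactivates the ring against a second acylation.

Step 2
Reactants: 3 4-(2,4-dihydroxyphenyl)-4-oxobutanoic acid
Product: 4 4-(2,4-dihydroxyphenyl)-N-methoxy-N-methyl-4-oxobutanamide
Conditions: MeNH(OMe)·HCl (1.2 equiv), EDC·HCl (1.2 equiv), HOBt (cat.), N-methylmorpholine (2.4 equiv), DMF, 0 → 20 °C
Reagents that add atoms: N,O-dimethylhydroxylamine hydrochloride, CNOC.Cl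
Why: Carbodiimide-mediated amide coupling through the HOBt active ester: the amine is far more nucleophilic than the phenols, the 2-OH is tied up in a hydrogen bond to the ketone, and any aryl ester formed at the 4-OH is itself an active ester that the amine cleaves.

Step 3
Reactants: 4 4-(2,4-dihydroxyphenyl)-N-methoxy-N-methyl-4-oxobutanamide
Product: 5 4-[2-hydroxy-4-(methoxymethoxy)phenyl]-N-methoxy-N-methyl-4-oxobutanamide
Conditions: MOMCl (1.1 equiv), K2CO3, acetone, 0 → 20 °C
Reagents that add atoms: chloromethyl methyl ether, COCCl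
Why: Regioselective Williamson etherification: the 2-OH is chelated to the ketone and stays protonated under K2CO3 in acetone, so only the more acidic free 4-OH is alkylated, as is routine for 2,4-dihydroxyaryl ketones.

Step 4
Reactants: 5 4-[2-hydroxy-4-(methoxymethoxy)phenyl]-N-methoxy-N-methyl-4-oxobutanamide
Product: 7 N-methoxy-N-methyl-2-[7-(methoxymethoxy)-4-oxo-4H-chromen-3-yl]acetamide, via enaminone 6 (not isolated)
Conditions: Me2NCH(OMe)2 (3 equiv), PhMe, 95 °C
Reagents that add atoms: N,N-dimethylformamide dimethyl acetal, COC(OC)N(C)C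
Why: Enaminone-based chromone synthesis: the acetal condenses at the ketone α-methylene, which is more acidic than the amide α-methylene, and the ortho phenol then adds to the enaminone carbon (oxa-Michael addition) and dimethylamine is eliminated, as in the conversion of 2-hydroxydeoxybenzoins into isoflavones.

Step 5
Reactants: 8 methyl acetoacetate; 9 prenyl bromide
Product: 10 methyl 2-acetyl-5-methylhex-4-enoate (racemic)
Conditions: 8 (1.5 equiv), NaH, THF, 0 °C; then 9, 0 → 20 °C
Reagents that add atoms: none
Why: Acetoacetic ester alkylation: SN2 C-alkylation of the sodium enolate by the allylic bromide, with 8 in excess to suppress dialkylation; the new centre forms as the racemate and becomes sp2 in the pyranone.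

Step 6
Reactants: 10 methyl 2-acetyl-5-methylhex-4-enoate; 7 N-methoxy-N-methyl-2-[7-(methoxymethoxy)-4-oxo-4H-chromen-3-yl]acetamide
Product: 12 methyl 6-[7-(methoxymethoxy)-4-oxo-4H-chromen-3-yl]-2-(3-methylbut-2-en-1-yl)-3,5-dioxohexanoate, via dilithium dienolate 11 (not isolated)
Conditions: 10 (2.5 equiv), LiN(iPr)2 (5.1 equiv), THF, −78 → 0 °C; then 7, −78 → −20 °C; AcOH
Reagents that add atoms: none
Why: Claisen-type γ-acylation of a Huckin–Weiler β-keto ester dianion by a Weinreb amide: the terminal carbanion is the more reactive site, the chelated tetrahedral adduct survives until the quench so that no second addition occurs, the 3-alkylchromone is a poor Michael acceptor at low temperature, and the excess of 11 covers loss to deprotonation of the acidic methylene of 7; C2 stays racemic and is lost in step 7.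

Step 7
Reactants: 12 methyl 6-[7-(methoxymethoxy)-4-oxo-4H-chromen-3-yl]-2-(3-methylbut-2-en-1-yl)-3,5-dioxohexanoate
Product: 13 4-hydroxy-6-{[7-(methoxymethoxy)-4-oxo-4H-chromen-3-yl]methyl}-3-(3-methylbut-2-en-1-yl)-2H-pyran-2-one
Conditions: DBU (1.5 equiv), PhMe, 20 → 60 °C; aq citric acid work-up
Reagents that add atoms: none
Why: Base-mediated lactonisation of a 3,5-dioxo ester (intramolecular enol O-acylation with loss of methanol), the standard route to 4-hydroxy-2-pyranones, driven by the stable conjugated pyranone anion.

Step 8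
Reactants: 13 4-hydroxy-6-{[7-(methoxymethoxy)-4-oxo-4H-chromen-3-yl]methyl}-3-(3-methylbut-2-en-1-yl)-2H-pyran-2-one
Product: 14 4-methoxy-6-{[7-(methoxymethoxy)-4-oxo-4H-chromen-3-yl]methyl}-3-(3-methylbut-2-en-1-yl)-2H-pyran-2-one
Conditions: Me2SO4 (1.2 equiv), K2CO3, acetone, 50 °C
Reagents that add atoms: dimethyl sulfate, COS(=O)(=O)OC
Why: O-Methylation of the vinylogous acid (Williamson-type alkylation of the pyranone anion), for which Me2SO4 with K2CO3 in acetone is the usual way to the 4-methoxy-2-pyranone; C3 is blocked by the prenyl group and no other hydroxyl is free, so the future 4'-methyl ether is placed without a selective methylation.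

Step 9
Reactants: 14 4-methoxy-6-{[7-(methoxymethoxy)-4-oxo-4H-chromen-3-yl]methyl}-3-(3-methylbut-2-en-1-yl)-2H-pyran-2-one
Product: 15 6-[(7-hydroxy-4-oxo-4H-chromen-3-yl)methyl]-4-methoxy-3-(3-methylbut-2-en-1-yl)-2H-pyran-2-one
Conditions: HCl (1.25 M in MeOH), 40 °C
Reagents that add atoms: none
Why: Acid-catalysed cleavage of the aryl methoxymethyl acetal by transacetalisation to methanol: at this stage the prenyl group has no neighbouring phenol to cyclise onto and the pyranone enol ether can only exchange degenerately with the solvent.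

Step 10
Reactants: 15 6-[(7-hydroxy-4-oxo-4H-chromen-3-yl)methyl]-4-methoxy-3-(3-methylbut-2-en-1-yl)-2H-pyran-2-one
Product: 18 3-[2,6-dihydroxy-4-methoxy-3-(3-methylbut-2-en-1-yl)phenyl]-7-hydroxy-4H-chromen-4-one, via open-chain keto ester 16 (not isolated), via cyclohexenedione 17 (not isolated)
Conditions: Mg(OMe)2 (6 equiv), MeOH, 65 °C, Ar; then 10% aq AcOH, 0 °C
Reagents that add atoms: none
Why: Methoxide adds to the lactone carbonyl of the magnesium 7-phenolate of 15 and opens the ring to keto ester 16, whose (E)-enoate geometry, inherited from the ring, holds the ester carbon (future C2') on the same side as the ketone arm; proton exchange in methanol then gives, besides the unproductive C5' enolate, the C6' enolate at C1' (the methylene on chromone C3), which attacks the ester, expels methoxide to give dione 17 and ends as the aromatic ring after enolisation. The closest known reaction type is the alkoxide-induced conversion of 4-methoxy-6-alkyl-2-pyranones into phloroglucinol monomethyl ethers, a Claisen condensation of the enol lactone to cyclic 1,3-dione kind that Mg(OMe)2 also mediates with open-chain polyketo esters. Ring B is closed through the C1'–C2' bond in a 6-(enolendo)-exo-trig mode. No stereocentre is created, because C1' of 17 becomes an aromatic carbon. The selectivity needed is chemoselectivity for C-acylation at C1' over return to the pyranone and over methoxide attack at chromone C2: relactonisation is reversible whereas the C–C closure is made irreversible by aromatisation and by the magnesium chelate between the new 2'-phenolate and the C4 carbonyl, and the 7-phenolate together with the weak, chelating base keeps the chromone intact.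

Compound list
1 | resorcinol (benzene-1,3-diol) | Oc1cccc(O)c1 | starting material
2 | succinic anhydride | O=C1CCC(=O)O1 | starting material
3 | 4-(2,4-dihydroxyphenyl)-4-oxobutanoic acid | OC(=O)CCC(=O)c1ccc(O)cc1O | intermediate
4 | 4-(2,4-dihydroxyphenyl)-N-methoxy-N-methyl-4-oxobutanamide | CON(C)C(=O)CCC(=O)c1ccc(O)cc1O | intermediate
5 | 4-[2-hydroxy-4-(methoxymethoxy)phenyl]-N-methoxy-N-methyl-4-oxobutanamide | CON(C)C(=O)CCC(=O)c1ccc(OCOC)cc1O | intermediate
6 | 3-[(dimethylamino)methylidene]-4-[2-hydroxy-4-(methoxymethoxy)phenyl]-N-methoxy-N-methyl-4-oxobutanamide (push–pull alkene, geometry not fixed) | CON(C)C(=O)CC(=CN(C)C)C(=O)c1ccc(OCOC)cc1O | intermediate (not isolated)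
7 | N-methoxy-N-methyl-2-[7-(methoxymethoxy)-4-oxo-4H-chromen-3-yl]acetamide | CON(C)C(=O)Cc1coc2cc(OCOC)ccc2c1=O | intermediate
8 | methyl acetoacetate | COC(=O)CC(C)=O | starting material
9 | prenyl bromide (1-bromo-3-methylbut-2-ene) | CC(C)=CCBr | starting material
10 | methyl 2-acetyl-5-methylhex-4-enoate (racemic) | COC(=O)C(CC=C(C)C)C(C)=O | intermediate
11 | dilithium 1-methoxy-2-(3-methylbut-2-en-1-yl)buta-1,3-diene-1,3-diolate (dianion of 10) | [Li+].[Li+].COC([O-])=C(CC=C(C)C)C([O-])=C | intermediate (not isolated)
12 | methyl 6-[7-(methoxymethoxy)-4-oxo-4H-chromen-3-yl]-2-(3-methylbut-2-en-1-yl)-3,5-dioxohexanoate (racemic at C2, enolised in solution) | COC(=O)C(CC=C(C)C)C(=O)CC(=O)Cc1coc2cc(OCOC)ccc2c1=O | intermediate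
13 | 4-hydroxy-6-{[7-(methoxymethoxy)-4-oxo-4H-chromen-3-yl]methyl}-3-(3-methylbut-2-en-1-yl)-2H-pyran-2-one | O=c1oc(Cc2coc3cc(OCOC)ccc3c2=O)cc(O)c1CC=C(C)C | intermediate
14 | 4-methoxy-6-{[7-(methoxymethoxy)-4-oxo-4H-chromen-3-yl]methyl}-3-(3-methylbut-2-en-1-yl)-2H-pyran-2-one | O=c1oc(Cc2coc3cc(OCOC)ccc3c2=O)cc(OC)c1CC=C(C)C | intermediate
15 | 6-[(7-hydroxy-4-oxo-4H-chromen-3-yl)methyl]-4-methoxy-3-(3-methylbut-2-en-1-yl)-2H-pyran-2-one | O=c1oc(Cc2coc3cc(O)ccc3c2=O)cc(OC)c1CC=C(C)C | intermediate
16 | methyl (2E)-6-(7-hydroxy-4-oxo-4H-chromen-3-yl)-3-methoxy-2-(3-methylbut-2-en-1-yl)-5-oxohex-2-enoate | COC(=O)/C(CC=C(C)C)=C(/OC)CC(=O)Cc1coc2cc(O)ccc2c1=O | intermediate (not isolated)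
17 | 2-(7-hydroxy-4-oxo-4H-chromen-3-yl)-5-methoxy-4-(3-methylbut-2-en-1-yl)cyclohex-4-ene-1,3-dione (C2 transient and enolisable, no defined configuration) | COC1=C(CC=C(C)C)C(=O)C(c2coc3cc(O)ccc3c2=O)C(=O)C1 | intermediate (not isolated)
18 | 3-[2,6-dihydroxy-4-methoxy-3-(3-methylbut-2-en-1-yl)phenyl]-7-hydroxy-4H-chromen-4-one (no stereocentre) | COc1cc(O)c(-c2coc3cc(O)ccc3c2=O)c(O)c1CC=C(C)C | target

Total step count: 10. Longest linear sequence: 9 steps (1, 2, 3, 4, 6, 7, 8, 9, 10 from resorcinol); step 5 is a one-step side branch.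

Steps most likely to fail

1. Step 10. After methanolysis the open-chain ester may only shuttle back to the pyranone through its more acidic C5' enolate, or the magnesium phenolate may leave solution, so that the C1' enolate never closes on C2'; cleavage of the C6' ketone by methoxide is a further drain. The fallback sets out from 14 and comes back at 18, and it inverts the order of unmasking and ring construction. Neutral, soluble 14, whose electron-poorer chromone also makes the C1' hydrogens more acidic, is heated with Mg(OMe)2 in MeOH. It should pass through methyl (2E)-3-methoxy-6-[7-(methoxymethoxy)-4-oxo-4H-chromen-3-yl]-2-(3-methylbut-2-en-1-yl)-5-oxohex-2-enoate F1 and 5-methoxy-2-[7-(methoxymethoxy)-4-oxo-4H-chromen-3-yl]-4-(3-methylbut-2-en-1-yl)cyclohex-4-ene-1,3-dione F2 to 3-[2,6-dihydroxy-4-methoxy-3-(3-methylbut-2-en-1-yl)phenyl]-7-(methoxymethoxy)-4H-chromen-4-one F3. The acetal of F3 is then cleaved with dilute HCl in MeOH at 20–40 °C, kept short to spare the ortho-prenyl phenol, to give 18.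

2. Step 6. Proton transfer from the acidic methylene of 7 to the dianion, or conjugate addition of the dianion to chromone C2, may outrun acylation. The fallback sets out from 7 and 10 and comes back at 12, and it replaces acylation by aldol addition followed by oxidation. Amide 7 is reduced with iBu2AlH (1.1 equiv, THF, −78 °C), where the chelating N-methoxy-N-methylamide should react well before the doubly vinylogous chromone carbonyl, to 2-[7-(methoxymethoxy)-4-oxo-4H-chromen-3-yl]acetaldehyde F4. Crude F4 is added at −78 °C to dianion 11, where addition to an aldehyde is fast enough to outrun proton transfer, to give methyl 5-hydroxy-6-[7-(methoxymethoxy)-4-oxo-4H-chromen-3-yl]-2-(3-methylbut-2-en-1-yl)-3-oxohexanoate F5 as a mixture of diastereomers. Dess–Martin periodinane (CH2Cl2, NaHCO3, 20 °C) then oxidises the carbinol and returns to 12; both stereocentres of F5 are erased on the way to 13.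

3. Step 8. The ambident pyranone anion may be alkylated at the lactone oxygen, giving the isomeric 2-methoxy-4-pyranone in place of 14. The fallback sets out from 10 (with 7 as acyl partner) and comes back at 14, and it installs the methyl ether before any pyranone exists. Keto ester 10 is converted with HC(OMe)3 and catalytic TsOH in MeOH into methyl (2E)-3-methoxy-2-(3-methylbut-2-en-1-yl)but-2-enoate F6. γ-Deprotonation with LiN(iPr)2 (THF, −78 °C) gives lithium 1,3-dimethoxy-2-(3-methylbut-2-en-1-yl)buta-1,3-dien-1-olate F7, which is acylated by 7 (−78 → −20 °C, AcOH quench) to the open-chain ester F1 of the first fallback. DBU in toluene at 60 °C closes F1 to 14 with loss of methanol, so steps 6 to 8 are bypassed.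

Further compounds
F1 | step 10 | methyl (2E)-3-methoxy-6-[7-(methoxymethoxy)-4-oxo-4H-chromen-3-yl]-2-(3-methylbut-2-en-1-yl)-5-oxohex-2-enoate | COC(=O)/C(CC=C(C)C)=C(/OC)CC(=O)Cc1coc2cc(OCOC)ccc2c1=O
F2 | step 10 | 5-methoxy-2-[7-(methoxymethoxy)-4-oxo-4H-chromen-3-yl]-4-(3-methylbut-2-en-1-yl)cyclohex-4-ene-1,3-dione | COC1=C(CC=C(C)C)C(=O)C(c2coc3cc(OCOC)ccc3c2=O)C(=O)C1
F3 | step 10 | 3-[2,6-dihydroxy-4-methoxy-3-(3-methylbut-2-en-1-yl)phenyl]-7-(methoxymethoxy)-4H-chromen-4-one | COc1cc(O)c(-c2coc3cc(OCOC)ccc3c2=O)c(O)c1CC=C(C)C
F4 | step 6 | 2-[7-(methoxymethoxy)-4-oxo-4H-chromen-3-yl]acetaldehyde | O=CCc1coc2cc(OCOC)ccc2c1=O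
F5 | step 6 | methyl 5-hydroxy-6-[7-(methoxymethoxy)-4-oxo-4H-chromen-3-yl]-2-(3-methylbut-2-en-1-yl)-3-oxohexanoate (mixture of diastereomers) | COC(=O)C(CC=C(C)C)C(=O)CC(O)Cc1coc2cc(OCOC)ccc2c1=O
F6 | step 8 | methyl (2E)-3-methoxy-2-(3-methylbut-2-en-1-yl)but-2-enoate | COC(=O)/C(CC=C(C)C)=C(/OC)C
F7 | step 8 | lithium 1,3-dimethoxy-2-(3-methylbut-2-en-1-yl)buta-1,3-dien-1-olate | [Li+].COC([O-])=C(CC=C(C)C)C(OC)=C
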